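**Strategy.** The angelate carbinols C3 and C8 sit 1,6 across the ten-membered ring. Joining them gives a cis-decalin-4a,8a-diol whose ring A (C3–C8 through C4–C7) is the (S)-carvone ring and whose ring B (C3–C2–C1–C10–C9–C8) is a cyclohexene oxide. All lasting stereocentres (C1, C4, C5, C7, C9, C10) are therefore set on a rigid bicycle, and a single glycol cleavage of the C3–C8 bond then releases the cyclodecane-1,6-dione. The cleavage precursor carries the C9 acetate of the target and fluoride-labile silyl ethers on O4 and O5, so that only three mild steps follow.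

Key step: step 13

Remark: locants C1–C10 are those of the target ring (C7 isopropenyl, C4 and C10 methyl) and are kept for all intermediates; TES = triethylsilyl, MOP = 2-methoxyprop-2-yl.
Assumption: the C8 hydroxyl of 6 is drawn as the expected major epimer; the other epimer would converge in step 6.

Step 1
Reactants: 1 (S)-carvone
Product: 2 trans-carvone oxide
Conditions: H2O2 (35% aq), NaOH (cat.), MeOH, 0 °C
Reagents that add atoms: hydrogen peroxide, OO
Why: Weitz–Scheffer nucleophilic epoxidation of the enone, in which hydroperoxide adds to the β-carbon C5 along the axial path anti to the isopropenyl group, so the oxirane forms trans to it and fixes the C4–O bond of the target (C5 is inverted in step 2).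

Step 2
Reactants: 2 trans-carvone oxide
Product: 3 trans-4,5-diol ketone
Conditions: H2SO4 (1 M aq), THF, rt
Reagents that add atoms: water, O
Why: Acid-catalysed SN2 opening of the α,β-epoxy ketone, in which water attacks the secondary β-carbon C5 with inversion while the tertiary C4–O bond next to the carbonyl is kept, giving the trans-diol with O5 cis and O4 trans to the isopropenyl group.

Step 3
Reactants: 3 trans-4,5-diol ketone
Product: 4 bis-TES ketone
Conditions: Et3SiOTf (2.4 equiv), 2,6-lutidine, CH2Cl2, −78 → 0 °C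
Reagents that add atoms: triethylsilyl trifluoromethanesulfonate, CC[Si](CC)(CC)OS(=O)(=O)C(F)(F)F
Why: Silyl triflates silylate secondary and tertiary hydroxyls alike, and the two TES ethers mask O4 so that only one glycol is open to cleavage in step 13 and can later be removed by fluoride instead of acid.

Step 4
Reactants: 4 bis-TES ketone
Product: 6 8-hydroxy ketone, via potassium enolate 5 (not isolated)
Conditions: KN(SiMe3)2, THF, −78 °C; then 2-(phenylsulfonyl)-3-phenyloxaziridine, −78 °C; NH4Cl (aq)
Reagents that add atoms: 2-(phenylsulfonyl)-3-phenyloxaziridine, O=S(=O)(c1ccccc1)N1OC1c1ccccc1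
Why: Davis enolate hydroxylation, in which the ketone can enolise only towards C8 because C4 is quaternary and oxygen is transferred to the face opposite the axial C4 methyl group (hydroxyl trans to the isopropenyl group); this centre is oxidised again in step 6, and staying at the α-hydroxy-ketone level avoids a free 1,2-diketone, which would enolise towards C7 and erase that stereocentre.

Step 5
Reactants: 6 8-hydroxy ketone; 7 allylmagnesium bromide
Product: 8 3-allyl-3,8-diol
Conditions: CH2=CHCH2MgBr (3 equiv), THF, −78 → 0 °C; NH4Cl (aq)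
Reagents that add atoms: none
Why: Grignard 1,2-addition in which, in the ring A chair (isopropenyl, O4 and O5 equatorial, C4 methyl axial), the reagent attacks C3 along the axial path opposite the C4 methyl group, so the allyl group becomes axial and trans to the isopropenyl group and the C3 hydroxyl cis to it, the first equivalent being consumed by the free C8 hydroxyl.

Step 6
Reactants: 8 3-allyl-3,8-diol
Product: 9 3-allyl-3-hydroxy-8-ketone
Conditions: IBX, DMSO, rt
Reagents that add atoms: none
Why: IBX oxidises the secondary C8 alcohol without touching the tertiary C3 alcohol and without cleaving the glycol, and C7 keeps its configuration because its isopropenyl group already lies equatorial.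

Step 7
Reactants: 10 2-methylprop-2-en-1-ol
Product: 11 methallyl MOP ether
Conditions: 2-methoxypropene, PPTS (cat.), CH2Cl2, 0 °C; then Et3N
Reagents that add atoms: 2-methoxypropene, C=C(C)OC
Why: Acid-catalysed addition of the alcohol to the enol ether gives a mixed ketal that withstands s-BuLi and is later removed by a trace of acid in methanol.

Step 8
Reactants: 9 3-allyl-3-hydroxy-8-ketone; 11 methallyl MOP ether
Product: 14 diene diol, via lithiated ether 12 (not isolated), via allyltitanium reagent 13 (not isolated)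
Conditions: 11 (3 equiv), s-BuLi, THF, −78 °C; ClTi(OiPr)3, −78 °C; then 9, −78 → −30 °C; NaHCO3 (aq)
Reagents that add atoms: none
Why: γ-Alkoxyallyl titanium reagents add to ketones through their oxygen-bearing carbon in a closed six-membered chair (Zimmerman–Traxler-type allyl transfer); with titanium held by the neighbouring C3 oxygen the C3 branch lies axial and C7 equatorial in that chair, so the (Z)-enol-ether oxygen becomes O9 cis to the new C8 hydroxyl in the ring to be closed, while approach to C8 along the equatorial path, away from the syn-axial C4 methyl, places the C8 hydroxyl cis to the C3 hydroxyl.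

Step 9
Reactants: 14 diene diol
Product: 15 cis-octalin diol 9-O-MOP ether
Conditions: second-generation Grubbs catalyst RuCl2(=CHPh)(SIMes)(PCy3) (5 mol %), toluene, 60 °C
Reagents that add atoms: none
Why: Ring-closing olefin metathesis in which the ruthenium carbene formed at the allyl terminus closes onto the 1,1-disubstituted alkene of the C8 branch to give the trisubstituted C1–C10 cyclohexene, the axial C3 and equatorial C8 branches being cis so that a cis-decalin results, while the isopropenyl group is trans to the allyl group and cannot bridge.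

Step 10
Reactants: 15 cis-octalin diol 9-O-MOP ether
Product: 16 allylic alcohol
Conditions: PPTS (0.05 equiv), MeOH, 0 °C
Reagents that add atoms: none
Why: Acid-catalysed methanolysis of the mixed ketal is much faster than cleavage of the TES ethers, so only O9 is released.

Step 11
Reactants: 16 allylic alcohol
Product: 17 epoxy triol
Conditions: VO(acac)2 (5 mol %), tBuOOH (1.2 equiv), CH2Cl2, 0 °C
Reagents that add atoms: tert-butyl hydroperoxide, CC(C)(C)OO
Why: Hydroxyl-directed epoxidation in which the vanadium-bound peroxide is delivered to the C1–C10 alkene from the face of the pseudoaxial allylic C9 hydroxyl, which is also the face of both homoallylic ring-fusion hydroxyls, so the oxirane forms cis to O9 and sets C1 and C10, while the undirected isopropenyl group reacts far more slowly.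

Step 12
Reactants: 17 epoxy triol
Product: 18 cleavage precursor (9-acetate)
Conditions: Ac2O, pyridine, DMAP (cat.), CH2Cl2, 0 °C → rt
Reagents that add atoms: acetic anhydride, CC(=O)OC(C)=O
Why: DMAP-catalysed acylation occurs only at the secondary C9 hydroxyl because both ring-fusion hydroxyls are tertiary, which installs the acetate of the target and takes the C8/C9 glycol out of reach of Pb(OAc)4.

Step 13
Reactants: 18 cleavage precursor (9-acetate)
Product: 20 epoxy cyclodecane-1,6-dione, via cyclic plumbate 19 (not isolated)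
Conditions: Pb(OAc)4 (1.2 equiv), pyridine, CH2Cl2, −20 → 0 °C; cold filtration, crude product used at once
Reagents that add atoms: none
Why: Tetravalent lead exchanges two acetates for the cis C3 and C8 hydroxyls to give the five-membered plumbate diester 19, which breaks down in one concerted two-electron step into the C3 and C8 ketones and Pb(OAc)2 (divalent lead); this is the Criegee glycol cleavage, known to turn cis-decalin-4a,8a-diols into cyclodecane-1,6-diones. No ring is closed by bond formation: the ten-membered carbocycle appears because the zero-atom bridge of the bicyclo[4.4.0] core is cut, so rings A and B merge into their common perimeter. No stereocentre is created, and C1, C4, C5, C7, C9 and C10 are carried over unchanged. Chemoselectivity rests on the substrate: O4 and O5 are silylated and O9 is acetylated, so the ring-fusion glycol is the only free 1,2-diol, and its hydroxyls are gauche (one axial, one equatorial on ring A) as the cyclic ester requires. The epoxide, the isopropenyl group and the esters do not react with Pb(OAc)4 at this temperature. Pyridine buffers the acetic acid released, and the cold neutral medium with immediate reduction of crude 20 guards against epimerisation at C7 and β-elimination of the β,γ-epoxy ketones.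

Step 14
Reactants: 20 epoxy cyclodecane-1,6-dione
Product: 21 (3S,8S)-diol
Conditions: Zn(BH4)2, Et2O, −20 → 0 °C; NH4Cl (aq)
Reagents that add atoms: none
Why: Zn(BH4)2 reduces both ketones under neutral conditions that spare the acetate, the epoxide and the silyl ethers and give no chance for acyl migration; hydride should reach each carbonyl from the outer face of the folded ring, anti to the transannular carbonyl, which at C8 is the face selected by zinc bridging the ketone and the C9 ester oxygen (Cram-chelate sense, O8 cis to O9) and at C3 is the Felkin–Anh face anti to the non-chelating C4 silyloxy group (O3 trans to O4), so the 3S,8S-diol is expected.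

Step 15
Reactants: 21 (3S,8S)-diol; 22 angelic acid (two equivalents are built into the product)
Product: 24 bis-angelate, via mixed anhydride 23 (not isolated)
Conditions: 22 (4 equiv), 2,4,6-Cl3C6H2COCl (4 equiv), Et3N (8 equiv), toluene, rt; then 21, toluene, 75 °C
Reagents that add atoms: angelic acid (the second equivalent of 22), C/C=C(/C)C(=O)O
Why: Yamaguchi-type esterification in which the mixed anhydride of angelic and 2,4,6-trichlorobenzoic acid acylates each of the two secondary hydroxyls once (two angeloyl units in all, with retention at C3 and C8), and working without DMAP keeps the (Z)-double bond from isomerising to the tiglate.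

Step 16
Reactants: 24 bis-angelate
Product: 25 CNP0249359.1
Conditions: HF·pyridine, pyridine, THF, 0 °C → rt
Reagents that add atoms: none
Why: Fluoride cleaves both Si–O bonds (secondary O5 and tertiary O4) under buffered, nearly neutral conditions that leave the three esters and the trisubstituted epoxide untouched, which an acid-labile acetal at this point would not allow.

**Compound list**

1 | (S)-carvone, (5S)-2-methyl-5-(prop-1-en-2-yl)cyclohex-2-en-1-one | CC1=CC[C@@H](CC1=O)C(C)=C | starting material
2 | trans-carvone oxide, (1S,4S,6S)-1-methyl-4-(prop-1-en-2-yl)-7-oxabicyclo[4.1.0]heptan-2-one | C=C(C)[C@H]1C[C@@H]2O[C@]2(C)C(=O)C1 | intermediate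
3 | (2S,3R,5S)-2,3-dihydroxy-2-methyl-5-(prop-1-en-2-yl)cyclohexan-1-one | C=C(C)[C@H]1C[C@@H](O)[C@](C)(O)C(=O)C1 | intermediate
4 | (2S,3R,5S)-2-methyl-5-(prop-1-en-2-yl)-2,3-bis(triethylsilyloxy)cyclohexan-1-one | C=C(C)[C@H]1C[C@@H](O[Si](CC)(CC)CC)[C@](C)(O[Si](CC)(CC)CC)C(=O)C1 | intermediate
5 | potassium enolate of 4 (C3=C8 enolate; not isolated) | C=C(C)[C@H]1C[C@@H](O[Si](CC)(CC)CC)[C@](C)(O[Si](CC)(CC)CC)C(O[K])=C1 | intermediate
6 | (2S,3R,5R,6R)-6-hydroxy-2-methyl-5-(prop-1-en-2-yl)-2,3-bis(triethylsilyloxy)cyclohexan-1-one (C8 hydroxyl trans to isopropenyl) | C=C(C)[C@H]1C[C@@H](O[Si](CC)(CC)CC)[C@](C)(O[Si](CC)(CC)CC)C(=O)[C@@H]1O | intermediate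
7 | allylmagnesium bromide | C=CC[Mg]Br | starting material
8 | 3-allyl-3,8-diol of ring A; allyl and C8 hydroxyl trans, C3 hydroxyl cis to the isopropenyl group; O4,O5-bis-TES | C=C(C)[C@H]1C[C@@H](O[Si](CC)(CC)CC)[C@](C)(O[Si](CC)(CC)CC)[C@](O)(CC=C)[C@@H]1O | intermediate
9 | 3-allyl-3-hydroxy-8-ketone of ring A (allyl trans to isopropenyl); O4,O5-bis-TES | C=C(C)[C@H]1C[C@@H](O[Si](CC)(CC)CC)[C@](C)(O[Si](CC)(CC)CC)[C@](O)(CC=C)C1=O | intermediate
10 | 2-methylprop-2-en-1-ol | C=C(C)CO | starting material
11 | 3-(2-methoxypropan-2-yloxy)-2-methylprop-1-ene (methallyl MOP ether) | C=C(C)COC(C)(C)OC | intermediate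
12 | lithiated 11, 1-lithio-1-(2-methoxypropan-2-yloxy)-2-methylallyl species (not isolated) | [Li]C(OC(C)(C)OC)C(C)=C | intermediate
13 | (Z)-[3-(2-methoxypropan-2-yloxy)-2-methylallyl]titanium triisopropoxide (not isolated) | CC(C)O[Ti](OC(C)C)(OC(C)C)C/C(C)=C\OC(C)(C)OC | intermediate
14 | diene diol: C3 allyl, C8 bearing CH(OMOP)C(CH3)=CH2; C3 and C8 hydroxyls cis to each other and to the isopropenyl group; C9 as in the target; O4,O5-bis-TES | C=C(C)[C@H]1C[C@@H](O[Si](CC)(CC)CC)[C@](C)(O[Si](CC)(CC)CC)[C@](O)(CC=C)[C@]1(O)[C@H](OC(C)(C)OC)C(C)=C | intermediate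
15 | cis-octalin-3,8-diol with C1=C10 alkene, 9-O-MOP, O4,O5-bis-TES | C=C(C)[C@H]1C[C@@H](O[Si](CC)(CC)CC)[C@](C)(O[Si](CC)(CC)CC)[C@]4(O)CC=C(C)[C@@H](OC(C)(C)OC)[C@]14O | intermediate
16 | cis-octalin-3,8,9-triol (9-hydroxyl cis to both ring-fusion hydroxyls), O4,O5-bis-TES | C=C(C)[C@H]1C[C@@H](O[Si](CC)(CC)CC)[C@](C)(O[Si](CC)(CC)CC)[C@]4(O)CC=C(C)[C@@H](O)[C@]14O | intermediate
17 | 1,10-epoxy-cis-decalin-3,8,9-triol (epoxide cis to the 9-hydroxyl), O4,O5-bis-TES | C=C(C)[C@H]1C[C@@H](O[Si](CC)(CC)CC)[C@](C)(O[Si](CC)(CC)CC)[C@]4(O)C[C@H]2O[C@@]2(C)[C@@H](O)[C@]14O | intermediate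
18 | cleavage precursor: 9-O-acetyl-1,10-epoxy-cis-decalin-3,8-diol (decalin-4a,8a-diol), O4,O5-bis-TES | C=C(C)[C@H]1C[C@@H](O[Si](CC)(CC)CC)[C@](C)(O[Si](CC)(CC)CC)[C@]4(O)C[C@H]2O[C@@]2(C)[C@@H](OC(C)=O)[C@]14O | intermediate
19 | cyclic plumbate diester of 18, O3–Pb(OAc)2–O8 (not isolated) | C=C(C)[C@H]1C[C@@H](O[Si](CC)(CC)CC)[C@](C)(O[Si](CC)(CC)CC)[C@]4(O5)C[C@H]2O[C@@]2(C)[C@@H](OC(C)=O)[C@]14O[Pb]5(OC(C)=O)OC(C)=O | intermediate
20 | 9-acetoxy-1,10-epoxy-4,5-bis(triethylsilyloxy)germacr-11(12)-ene-3,8-dione | C=C(C)[C@H]1C[C@@H](O[Si](CC)(CC)CC)[C@](C)(O[Si](CC)(CC)CC)C(=O)C[C@H]2O[C@@]2(C)[C@@H](OC(C)=O)C1=O | intermediate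
21 | (3S,8S)-9-acetoxy-1,10-epoxy-4,5-bis(triethylsilyloxy)germacr-11(12)-ene-3,8-diol | C=C(C)[C@H]1C[C@@H](O[Si](CC)(CC)CC)[C@](C)(O[Si](CC)(CC)CC)[C@@H](O)C[C@H]2O[C@@]2(C)[C@@H](OC(C)=O)[C@H]1O | intermediate
22 | angelic acid, (Z)-2-methylbut-2-enoic acid | C/C=C(/C)C(=O)O | starting material
23 | angelic 2,4,6-trichlorobenzoic anhydride (not isolated) | C/C=C(/C)C(=O)OC(=O)c1c(Cl)cc(Cl)cc1Cl | intermediate
24 | 9-O-acetyl-3,8-di-O-angeloyl-1,10-epoxy-4,5-bis-O-triethylsilyl compound | C=C(C)[C@H]1C[C@@H](O[Si](CC)(CC)CC)[C@](C)(O[Si](CC)(CC)CC)[C@@H](OC(=O)/C(C)=C\C)C[C@H]2O[C@@]2(C)[C@@H](OC(C)=O)[C@H]1OC(=O)/C(C)=C\C | intermediate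
25 | CNP0249359.1, (1R,3S,4S,5R,7R,8S,9S,10R)-9-acetoxy-1,10-epoxy-4,5-dihydroxygermacr-11(12)-ene-3,8-diyl bis[(Z)-2-methylbut-2-enoate] | C=C(C)[C@H]1C[C@@H](O)[C@](C)(O)[C@@H](OC(=O)/C(C)=C\C)C[C@H]2O[C@@]2(C)[C@@H](OC(C)=O)[C@H]1OC(=O)/C(C)=C\C | target

**Total step count:** 16. **Longest linear sequence:** 15 steps (steps 1–6 and 8–16, from (S)-carvone).

**Steps most likely to fail**

1. Step 8. The reagent may attack C8 with poor facial selectivity, since one face is shielded by the syn-axial C4 methyl and the other by the axial C3 allyl group. The closed, C3-oxygen-bound transition state may also be lost, which would give the wrong relative configuration at C9. The fallback sets out from 9 and returns at 16. 2-Methylallylmagnesium chloride, a small and very reactive allyl nucleophile that creates no stereocentre at C9, is added to 9 to give the methallyl carbinol F1. Ring-closing metathesis with the second-generation Grubbs catalyst then gives the octalin diol F2 with a C9 methylene. Allylic oxidation with SeO2 (cat.)/tBuOOH (ene reaction followed by a [2,3]-shift) hydroxylates C9, the ring CH2 next to the methyl-bearing alkene carbon. Oxygen should arrive from the convex face on which the ring-fusion hydroxyls lie, and the trisubstituted ring alkene should react ahead of the isopropenyl group, so the product is allylic alcohol 16.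

2. Step 14. Hydride delivery to the flexible ten-membered dione may show poor facial selectivity, above all at C8, where zinc binds an ester oxygen only weakly and Felkin–Anh attack would give the 8-epimer. The fallback sets out from 17 and returns at 24. O9 of 17 is protected under neutral conditions (2-(4-methoxybenzyloxy)-4-methylquinoline, MeOTf, MgO, PhCF3) as the 4-methoxybenzyl ether F3. Pb(OAc)4 cleavage as in step 13 gives the dione F4. Zn(BH4)2 can now chelate the C8 carbonyl and the ether oxygen firmly (Cram-chelate reduction), while C3 reacts in the Felkin–Anh sense, to give the diol F5. Acylation as in step 15 gives the bis-angelate F6, DDQ (CH2Cl2, pH 7 buffer) removes the 4-methoxybenzyl group to give the C9 alcohol F7, and acetylation (Ac2O, pyridine, DMAP) returns to 24.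

3. Step 15. Under hot, basic conditions the (Z)-2-methylbut-2-enoyl group may isomerise to the (E)-isomer, acylation of the hindered C3 hydroxyl may be slow, and the acetyl group may migrate from O9 to O8 while O8 is free. The fallback sets out from 21 and returns at 24. Both hydroxyls of 21 are esterified at low temperature with 2-[bis(2,2,2-trifluoroethoxy)phosphoryl]propanoic acid (DCC, DMAP cat., CH2Cl2, 0 °C) to give the bis-phosphonate F8. The two angelate double bonds are then built in place by Z-selective Still–Gennari olefination with acetaldehyde (KN(SiMe3)2, 18-crown-6, THF, −78 °C), which gives 24.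

**Further compounds**

F1 | step 8 | methallyl carbinol: C3 allyl, C8 2-methylallyl, C3 and C8 hydroxyls cis, O4,O5-bis-TES | C=C(C)[C@H]1C[C@@H](O[Si](CC)(CC)CC)[C@](C)(O[Si](CC)(CC)CC)[C@](O)(CC=C)[C@]1(O)CC(C)=C
F2 | step 8 | cis-octalin-3,8-diol with C1=C10 alkene and C9 methylene, O4,O5-bis-TES | C=C(C)[C@H]1C[C@@H](O[Si](CC)(CC)CC)[C@](C)(O[Si](CC)(CC)CC)[C@]4(O)CC=C(C)C[C@]14O
F3 | step 14 | 9-O-(4-methoxybenzyl)-1,10-epoxy-cis-decalin-3,8-diol, O4,O5-bis-TES | C=C(C)[C@H]1C[C@@H](O[Si](CC)(CC)CC)[C@](C)(O[Si](CC)(CC)CC)[C@]4(O)C[C@H]2O[C@@]2(C)[C@@H](OCc2ccc(OC)cc2)[C@]14O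
F4 | step 14 | 9-(4-methoxybenzyloxy)-1,10-epoxy-4,5-bis(triethylsilyloxy)germacr-11(12)-ene-3,8-dione | C=C(C)[C@H]1C[C@@H](O[Si](CC)(CC)CC)[C@](C)(O[Si](CC)(CC)CC)C(=O)C[C@H]2O[C@@]2(C)[C@@H](OCc2ccc(OC)cc2)C1=O
F5 | step 14 | (3S,8S)-9-(4-methoxybenzyloxy)-1,10-epoxy-4,5-bis(triethylsilyloxy)germacr-11(12)-ene-3,8-diol | C=C(C)[C@H]1C[C@@H](O[Si](CC)(CC)CC)[C@](C)(O[Si](CC)(CC)CC)[C@@H](O)C[C@H]2O[C@@]2(C)[C@@H](OCc2ccc(OC)cc2)[C@H]1O
F6 | step 14 | 3,8-di-O-angeloyl-9-O-(4-methoxybenzyl)-4,5-bis-O-triethylsilyl compound | C=C(C)[C@H]1C[C@@H](O[Si](CC)(CC)CC)[C@](C)(O[Si](CC)(CC)CC)[C@@H](OC(=O)/C(C)=C\C)C[C@H]2O[C@@]2(C)[C@@H](OCc2ccc(OC)cc2)[C@H]1OC(=O)/C(C)=C\C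
F7 | step 14 | 3,8-di-O-angeloyl-4,5-bis-O-triethylsilyl C9 alcohol | C=C(C)[C@H]1C[C@@H](O[Si](CC)(CC)CC)[C@](C)(O[Si](CC)(CC)CC)[C@@H](OC(=O)/C(C)=C\C)C[C@H]2O[C@@]2(C)[C@@H](O)[C@H]1OC(=O)/C(C)=C\C
F8 | step 15 | 3,8-bis-O-{2-[bis(2,2,2-trifluoroethoxy)phosphoryl]propanoyl} derivative of 21 | C=C(C)[C@H]1C[C@@H](O[Si](CC)(CC)CC)[C@](C)(O[Si](CC)(CC)CC)[C@@H](OC(=O)C(C)P(=O)(OCC(F)(F)F)OCC(F)(F)F)C[C@H]2O[C@@]2(C)[C@@H](OC(C)=O)[C@H]1OC(=O)C(C)P(=O)(OCC(F)(F)F)OCC(F)(F)F
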